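(The data come from a simulation with constants of no real substance; noise was put on by code.)

The flask holds G and Q at a ratio of 1.50, enough for the first exchange on every Q and a second exchange on half of them. The ledger therefore follows Q, the limiting reagent of the first exchange.

| setting | ochre | flask |
|---|---|---|
| Q | 0.41 M | 0.41 M |
| G | 0.615 M | 0.615 M |
| E | 0.205 M | 0.205 M |
| remark | the very flask that is asked about, followed so far |  |
| time |  | 12 min |

ochre run (percent of the Q charged)

| time / s | Q / % | Z / % |
|---|---|---|
| 12.0 | 93.4 | 0 |
| 30.0 | 87.1 | 0 |
| 60.0 | 77.5 | 0.4 |
| 90.0 | 69.0 | 1.2 |
| 120 | 61.0 | 2.6 |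

(each reading ± 1 percentage point)

- what was read earlier has a scatter of 1 percentage point, one standard deviation
- what has gone from Q into another species counts as reacted, even if it can come back
- the reaction counts as stopped when no species that holds the Q changes by six tenths of a point or more over the second half of the time

1. the state of affairs at 12 min: stopped, and by what, or still going (all of Q has reacted / G has run out first / it is still moving / forward and back rates have come level)
2. part of the Q gone at 12 min
3. the Z standing at 12 min, as a percentage of the Q charged
4. the X standing at 12 min, as a percentage of the Q charged

The first entry is Q still standing. It is reckoned from the loss constant of Q, the natural logarithm of charged over standing Q, divided by the time, a pseudo-first-order constant. The last reading gives 0.247 min⁻¹, and the reading at 60.0 s gives 0.255 min⁻¹. Carried forward, this reckoning gives: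

Q standing at 12 min = exp(−loss constant × time) = 5.15 %

Q gone = 94.8 %

Fall of Q over the second half of the time = 18 percentage points

Share of the G charged taken, at one G per Q gone = 63.2 %

This ledger therefore has the flask still moving, with G in hand. Its other entries stay open: at 120 s Z reads 2.6 % and a remainder of 36.4 % stands in no reading.

The forecast says it is still moving, with 84 % of Q gone, Z at 23 % and X at 60 %, on the ground that “Z appears with a lag, so the route is sequential”. Its Q gone is lower than this ledger's.

In the flask it is still moving, with 91.5 % of Q gone, Z at 8.95 % and X at 23.6 %.

    Q + G ⇌ E + X (K = 14.0, k = 0.160 M⁻¹ min⁻¹)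
    X + G ⇌ E + Z (K = 0.350, k = 0.220 M⁻¹ min⁻¹)
    Q ⇌ D (K = 11.0, k = 0.170 min⁻¹)

At 12.0 min the flask uses Q on the way to D 2.4 times as fast as on the way to X, each forward rate taken by itself, and the ledger closes with D at 58.9 %, more than X and Z together, at a mean loss constant of 0.205 min⁻¹. The neighbouring flask, charged with a quarter of that G, has 85.0 % of its Q gone at 12.0 min, so its mean loss constant is still 0.158 min⁻¹, which is 77.1 % of the first flask's.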